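**Strategy.** Ring D (C1'–C6', the methoxy-enedione) is made by ring expansion of a four-membered ring. Its contiguous O=C2'–C3'H=C4'(OMe)–C5'–O unit is brought in as a squarate-derived 4-hydroxycyclobutenone. This is attached through C5' to C6' of a 1,4-cyclohexadiene (future ring C) that already carries the chromone on C1' and the labdane on C12. Heat opens the cyclobutenone to a dienylketene; 6π electrocyclisation then joins C2' to C1', building the quaternary carbon anti to the C12 side chain, and ketonisation gives the cis-fused enedione. The precursor comes from a catalyst-controlled Diels–Alder reaction of a levopimaric acid-derived labdatriene with 3-iodopropynal, chromone annulation and alkenylmagnesium addition to methyl semisquarate.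

Key step: step 20

Remark on numbering: labdane atoms are C1–C20 (rings A/B; C11–C16 side chain). Ring C is C12, C13, C14, C15, C6', C1'. Ring D is C1' (quaternary, bonded to C12 and chromone C2), C2' (C=O), C3' (CH), C4' (C–OMe), C5' (C=O), C6' (CH, bonded to C15).

Remark on supply: levopimaric acid is taken as a purchasable resin acid (it is also obtained from pine oleoresin through its amine salt).

Remark on step 13: the oxazaborolidinium ion, through its formyl C–H···O binding, has to deliver the ynal to the diene face that gives 12R; a model run settles the choice of catalyst enantiomer.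

Step 1
Reactants: 1 levopimaric acid
Product: 2 methyl levopimarate
Conditions: MeI, K2CO3, DMF, 23 °C, argon, dark
Reagents that add atoms: iodomethane (CI)
Why: SN2 O-methylation of the carboxylate under non-acidic conditions masks C18 as an ester without isomerising the acid-labile ring C diene.

Step 2
Reactants: 2 methyl levopimarate
Product: 4 keto acetal ester (methyl 12,12-dimethoxy-8-oxo-13,14,15,16,17-pentanorlabdan-18-oate), via keto aldehyde 3 (not isolated)
Conditions: O3, CH2Cl2/MeOH 4:1, −78 °C; TsOH·H2O (cat.), 23 °C; NaHCO3, Me2S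
Reagents that add atoms: ozone ([O-][O+]=O); methanol (CO)
Why: Ozonolysis of both ring C alkenes (C8=C14 and C12=C13) excises C13/C14 with the isopropyl group and leaves the C8 ketone and the C12 aldehyde, of which only the unhindered aldehyde is acetalised; the trans-decalin and the equatorial C9 side chain are untouched.

Step 3
Reactants: 4 keto acetal ester
Product: 5 methyl 12,12-dimethoxy-13,14,15,16-tetranorlabd-8(17)-en-18-oate
Conditions: Ph3PCH3Br, KOtBu, toluene, 0 to 60 °C
Reagents that add atoms: methyltriphenylphosphonium bromide (C[P+](c1ccccc1)(c1ccccc1)c1ccccc1.[Br-])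
Why: Wittig methylenation converts the C8 ketone into the 8(17)-exocyclic alkene; the ester has no α-hydrogen and C9 keeps its equatorial, thermodynamically preferred configuration.

Step 4
Reactants: 5 exocyclic alkene
Product: 6 methyl 7α-hydroxy-12,12-dimethoxy-13,14,15,16-tetranorlabd-8(17)-en-18-oate
Conditions: SeO2 (0.5 equiv), t-BuOOH (decane solution), CH2Cl2, 23 °C
Reagents that add atoms: tert-butyl hydroperoxide (CC(C)(C)OO); selenium dioxide (O=[Se]=O)
Why: Allylic oxidation by the ene/[2,3]-sigmatropic sequence removes the axial 7α-hydrogen and returns oxygen on the same face, giving the 7α-alcohol with the alkene back at C8=C17; the configuration is corrected in steps 5 and 6.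

Step 5
Reactants: 6 7α-alcohol
Product: 7 methyl 12,12-dimethoxy-7-oxo-13,14,15,16-tetranorlabd-8(17)-en-18-oate
Conditions: Dess–Martin periodinane, NaHCO3, CH2Cl2, 0 to 23 °C
Reagents that add atoms: none
Why: Dess–Martin oxidation of the allylic alcohol gives the exocyclic enone without touching acetal or ester; the enone is used at once.

Step 6
Reactants: 7 enone
Product: 8 12,12-dimethoxy-13,14,15,16-tetranorlabd-8(17)-ene-7β,18-diol
Conditions: LiAlH4, Et2O, −78 to 23 °C; aqueous NaOH work-up
Reagents that add atoms: none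
Why: LiAlH4 adds hydride 1,2 to the C7 carbonyl along the axial α-trajectory, which sets the equatorial 7β-alcohol, and reduces the C18 ester to the primary alcohol.

Step 7
Reactants: 8 diol acetal
Product: 9 7β,18-dihydroxy-13,14,15,16-tetranorlabd-8(17)-en-12-al
Conditions: pyridinium p-toluenesulfonate, acetone/H2O 10:1, 50 °C
Reagents that add atoms: water (O)
Why: Mild acid hydrolysis of the dimethyl acetal frees the C12 aldehyde; the allylic alcohol and the exocyclic alkene tolerate the weak acid.

Step 8
Reactants: 9 hydroxy aldehyde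
Product: 10 (12E)-7β,18-dihydroxy-15-norlabda-8(17),12-dien-14-al
Conditions: Ph3P=C(CH3)CHO (1.3 equiv), toluene, 90 °C
Reagents that add atoms: 2-(triphenylphosphoranylidene)propanal (CC(C=O)=P(c1ccccc1)(c1ccccc1)c1ccccc1)
Why: Wittig reaction of the formyl-stabilised ylide with the unhindered aldehyde gives the (12E)-2-methylenal under the thermodynamic control typical of stabilised ylides, and the product enal is too deactivated to react again.

Step 9
Reactants: 10 enal
Product: 11 (12E)-labda-8(17),12,14-triene-7β,18-diol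
Conditions: Ph3PCH3Br (3.5 equiv), KOtBu (3.3 equiv), THF, 0 to 23 °C
Reagents that add atoms: methyltriphenylphosphonium bromide (C[P+](c1ccccc1)(c1ccccc1)c1ccccc1.[Br-])
Why: Wittig methylenation of the enal completes the (12E)-1,3-diene; the excess ylide covers the two free hydroxyl groups.

Step 10
Reactants: 11 triene diol
Product: 13 (12E)-7β-(tert-butyldimethylsilyloxy)-18-(triethylsilyloxy)labda-8(17),12,14-triene, via mono-triethylsilyl ether 12 (not isolated)
Conditions: TESCl (1.05 equiv), imidazole, CH2Cl2, −40 °C; then TBSOTf, 2,6-lutidine, −40 to 0 °C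
Reagents that add atoms: chlorotriethylsilane (CC[Si](Cl)(CC)CC); tert-butyldimethylsilyl triflate (CC(C)(C)[Si](C)(C)OS(=O)(=O)C(F)(F)F)
Why: Stepwise silylation uses the higher reactivity of the primary C18 hydroxyl toward the chlorosilane; the silyl triflate then caps the secondary allylic C7 hydroxyl.

Step 11
Reactants: 14 propargyl alcohol
Product: 15 3-iodoprop-2-yn-1-ol
Conditions: N-iodosuccinimide, AgNO3 (10 mol %), acetone, 23 °C
Reagents that add atoms: N-iodosuccinimide (O=C1CCC(=O)N1I)
Why: Silver-catalysed electrophilic iodination of the terminal alkyne proceeds through the silver acetylide.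

Step 12
Reactants: 15 3-iodoprop-2-yn-1-ol
Product: 16 3-iodopropynal
Conditions: Dess–Martin periodinane, CH2Cl2, 0 °C; filtered through silica, used as a CH2Cl2 solution
Reagents that add atoms: none
Why: Dess–Martin oxidation of the propargylic alcohol gives the sensitive ynal without over-oxidation.

Step 13
Reactants: 13 silylated labdatriene; 16 3-iodopropynal
Product: 17 iodo enal (ring C as 1,4-cyclohexadiene: C12(H)–C13(Me)=C14H–C15H2–C6'(I)=C1'(CHO), 12R)
Conditions: 3,3-diphenyl-1-(o-tolyl)tetrahydropyrrolo[1,2-c][1,3,2]oxazaborole (20 mol %, the enantiomer that delivers 12R), HNTf2 (16 mol %), CH2Cl2, −78 to −40 °C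
Reagents that add atoms: none
Why: In this Lewis acid-catalysed Diels–Alder reaction of an acetylenic aldehyde the iodine-bearing β-carbon bonds to the unsubstituted diene terminus C15 and the formyl-bearing carbon to C12 ("ortho" orientation), and the chiral oxazaborolidinium ion shields one face of the bound ynal, so the only new stereocentre, C12 (R), is set by the catalyst and not by the remote decalin.

Step 14
Reactants: 17 iodo enal
Product: 18 iodo acid (C1'–CO2H)
Conditions: NaClO2, NaH2PO4, 2-methyl-2-butene, t-BuOH/H2O, 0 to 23 °C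
Reagents that add atoms: sodium chlorite ([Na+].[O-]Cl=O)
Why: Pinnick oxidation converts the hindered enal into the acid under buffered conditions that spare the silyl ethers, the alkenyl iodide and the skipped diene, because the scavenger alkene traps HOCl.

Step 15
Reactants: 19 2',4',6'-trihydroxyacetophenone
Product: 20 1-[2-hydroxy-4,6-bis(tert-butyldimethylsilyloxy)phenyl]ethanone
Conditions: TBSCl (2.1 equiv), imidazole, DMF, 0 to 23 °C
Reagents that add atoms: tert-butylchlorodimethylsilane (CC(C)(C)[Si](C)(C)Cl)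
Why: The para hydroxyl and one ortho hydroxyl are silylated first, while the remaining ortho hydroxyl, locked in a hydrogen bond to the acetyl group, stays free for the later chromone closure.

Step 16
Reactants: 18 iodo acid; 20 silylated acetophenone
Product: 22 1,3-diketone (C1'–CO–CH2–CO–aryl), via acid chloride 21 (not isolated)
Conditions: 18, 1-chloro-N,N,2-trimethylpropenylamine, CH2Cl2, 0 to 23 °C; added to 20 (1.5 equiv) and LiN(SiMe3)2 (4.5 equiv), THF, −78 to −10 °C; AcOH quench
Reagents that add atoms: none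
Why: The acid chloride, formed under neutral conditions, C-acylates the lithium dianion of 20 (Claisen condensation of the Baker–Venkataraman type) to give the 1,3-diketone that holds all carbons of the chromone.

Step 17
Reactants: 22 1,3-diketone
Product: 23 iodo chromone (5,7-bis(tert-butyldimethylsilyloxy)chromon-2-yl on C1', iodine on C6')
Conditions: pyridinium p-toluenesulfonate (0.2 equiv), 4 Å molecular sieves, toluene, 70 °C
Reagents that add atoms: none
Why: In this acid-catalysed cyclodehydration the free phenol adds to the ring C-side carbonyl (6-exo-trig) and loss of water aromatises the pyranone, which places the chromone on C1'.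

Step 18
Reactants: 24 dimethyl squarate
Product: 26 methyl semisquarate (3-methoxycyclobut-3-ene-1,2-dione), via hydroxycyclobutenone 25 (not isolated)
Conditions: LiAlH(OtBu)3, THF, −78 °C; then conc. HCl (cat.), CH2Cl2, 23 °C
Reagents that add atoms: none
Why: 1,2-Hydride reduction of one squarate carbonyl is followed by acid-promoted allylic transposition with loss of methanol, which gives the semisquarate with a hydrogen on the ring alkene.

Step 19
Reactants: 23 iodo chromone; 26 methyl semisquarate
Product: 28 4-hydroxy-3-methoxy-4-(ring C C6')cyclobut-2-en-1-one (both C5' epimers), via alkenylmagnesium chloride 27 (not isolated)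
Conditions: i-PrMgCl·LiCl (1.1 equiv), THF, −40 °C; then 26 (2 equiv), −78 °C; aqueous NH4Cl
Reagents that add atoms: none
Why: Iodine–magnesium exchange at −40 °C gives an alkenylmagnesium that the chromone tolerates and that adds 1,2 to the squarate carbonyl next to C–OMe (not to the vinylogous ester carbonyl); the new carbinol centre C5' forms as both epimers, which converge in step 20.

Step 20
Reactants: 28 hydroxycyclobutenone
Product: 31 silyl-protected enedione (ring D closed, 12R,1'S,6'R), via dienylketene 29 (not isolated), via dienol 30 (not isolated)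
Conditions: toluene (0.01 M, degassed), 100 °C; then Et3N (0.1 equiv), 23 °C
Reagents that add atoms: none
Why: Thermal conrotatory 4π ring opening breaks C2'–C5' and, because the hydroxyl rotates outward, places the ring C alkene C6'=C1' cis to the ketene; disrotatory 6π electrocyclisation of 29 then bonds the ketene carbon C2' to C1' and ketonisation of dienol 30 gives the enedione, so ring D arises from the four-membered ring by a two-carbon ring expansion. The closest known reaction type is the thermal rearrangement of 4-alkenyl-4-hydroxycyclobutenones to hydroquinones and, when the alkene terminus is fully substituted, to 6,6-disubstituted cyclohexadienones. Ring D closes by electrocyclisation at the C2'–C1' bond. C1' is controlled by the C12 stereocentre: the ketene carbon adds to the ring C face opposite the C11 side chain, which leaves the chromone cis to that chain. C6' is fixed in the ketonisation, where the cis-fused ketone (side chain pseudoaxial, free of strain against the C13 methyl) is expected to prevail under the equilibrating amine. The step needs outward torquoselectivity of the hydroxyl, secured by the donor oxygen, and 6π closure in preference to closure through the chromone C2=C3 bond, secured by the s-cis dienylketene geometry held in ring C.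

Step 21
Reactants: 31 silyl-protected enedione
Product: 32 C18 primary alcohol (7-O- and aryl silyl ethers retained)
Conditions: pyridinium p-toluenesulfonate (0.3 equiv), MeOH/CH2Cl2 1:1, 0 to 23 °C
Reagents that add atoms: none
Why: Acid-catalysed methanolysis removes the primary triethylsilyl ether selectively, because the secondary and the aryl tert-butyldimethylsilyl ethers react much more slowly.

Step 22
Reactants: 32 C18 alcohol
Product: 33 C18 aldehyde (tris-silyl dichrostachine H)
Conditions: Dess–Martin periodinane, NaHCO3, CH2Cl2, 0 to 23 °C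
Reagents that add atoms: none
Why: Dess–Martin oxidation of the neopentyl primary alcohol gives the C18 aldehyde, and the buffer avoids acid-induced epimerisation at C6'.

Step 23
Reactants: 33 tris-silyl ether
Product: 34 dichrostachine H
Conditions: HF·pyridine, pyridine/THF, 0 to 23 °C
Reagents that add atoms: none
Why: Fluoride-mediated desilylation frees the 7β-hydroxyl and both phenols without strong base, leaving aldehyde, enedione and alkenes intact.

**Compound list**

1 | levopimaric acid (abieta-8(14),12-dien-18-oic acid) | CC(C)C1=CC[C@H]2C(=C1)CC[C@@H]3[C@]2(C)CCC[C@@]3(C)C(=O)O | starting material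
2 | methyl levopimarate | CC(C)C1=CC[C@H]2C(=C1)CC[C@@H]3[C@]2(C)CCC[C@@]3(C)C(=O)OC | intermediate
3 | methyl 8,12-dioxo-13,14,15,16,17-pentanorlabdan-18-oate (C8 ketone, C12 aldehyde) | O=C1CC[C@@H]2[C@](C)(CCC[C@@]2(C)C(=O)OC)[C@H]1CC=O | intermediate
4 | methyl 12,12-dimethoxy-8-oxo-13,14,15,16,17-pentanorlabdan-18-oate | O=C1CC[C@@H]2[C@](C)(CCC[C@@]2(C)C(=O)OC)[C@H]1CC(OC)OC | intermediate
5 | methyl 12,12-dimethoxy-13,14,15,16-tetranorlabd-8(17)-en-18-oate | C=C1CC[C@@H]2[C@](C)(CCC[C@@]2(C)C(=O)OC)[C@H]1CC(OC)OC | intermediate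
6 | methyl 7α-hydroxy-12,12-dimethoxy-13,14,15,16-tetranorlabd-8(17)-en-18-oate | C=C1[C@H](O)C[C@@H]2[C@](C)(CCC[C@@]2(C)C(=O)OC)[C@H]1CC(OC)OC | intermediate
7 | methyl 12,12-dimethoxy-7-oxo-13,14,15,16-tetranorlabd-8(17)-en-18-oate | C=C1C(=O)C[C@@H]2[C@](C)(CCC[C@@]2(C)C(=O)OC)[C@H]1CC(OC)OC | intermediate
8 | 12,12-dimethoxy-13,14,15,16-tetranorlabd-8(17)-ene-7β,18-diol | C=C1[C@@H](O)C[C@@H]2[C@](C)(CCC[C@@]2(C)CO)[C@H]1CC(OC)OC | intermediate
9 | 7β,18-dihydroxy-13,14,15,16-tetranorlabd-8(17)-en-12-al | C=C1[C@@H](O)C[C@@H]2[C@](C)(CCC[C@@]2(C)CO)[C@H]1CC=O | intermediate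
10 | (12E)-7β,18-dihydroxy-15-norlabda-8(17),12-dien-14-al | C=C1[C@@H](O)C[C@@H]2[C@](C)(CCC[C@@]2(C)CO)[C@H]1C/C=C(\C)C=O | intermediate
11 | (12E)-labda-8(17),12,14-triene-7β,18-diol | C=C1[C@@H](O)C[C@@H]2[C@](C)(CCC[C@@]2(C)CO)[C@H]1C/C=C(\C)C=C | intermediate
12 | (12E)-18-(triethylsilyloxy)labda-8(17),12,14-trien-7β-ol | C=C1[C@@H](O)C[C@@H]2[C@](C)(CCC[C@@]2(C)CO[Si](CC)(CC)CC)[C@H]1C/C=C(\C)C=C | intermediate
13 | (12E)-7β-(tert-butyldimethylsilyloxy)-18-(triethylsilyloxy)labda-8(17),12,14-triene | C=C1[C@@H](O[Si](C)(C)C(C)(C)C)C[C@@H]2[C@](C)(CCC[C@@]2(C)CO[Si](CC)(CC)CC)[C@H]1C/C=C(\C)C=C | intermediate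
14 | propargyl alcohol | C#CCO | starting material
15 | 3-iodoprop-2-yn-1-ol | OCC#CI | intermediate
16 | 3-iodopropynal | O=CC#CI | intermediate
17 | iodo enal: (12R) ring C 1,4-cyclohexadiene with CHO on C1' and I on C6', decalin as in 13 | C=C1[C@@H](O[Si](C)(C)C(C)(C)C)C[C@@H]2[C@](C)(CCC[C@@]2(C)CO[Si](CC)(CC)CC)[C@H]1C[C@@H]1C(C)=CCC(I)=C1C=O | intermediate
18 | iodo acid: 17 with CO2H on C1' | C=C1[C@@H](O[Si](C)(C)C(C)(C)C)C[C@@H]2[C@](C)(CCC[C@@]2(C)CO[Si](CC)(CC)CC)[C@H]1C[C@@H]1C(C)=CCC(I)=C1C(=O)O | intermediate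
19 | 2',4',6'-trihydroxyacetophenone | CC(=O)c1c(O)cc(O)cc1O | starting material
20 | 1-[2-hydroxy-4,6-bis(tert-butyldimethylsilyloxy)phenyl]ethanone | CC(=O)c1c(O)cc(O[Si](C)(C)C(C)(C)C)cc1O[Si](C)(C)C(C)(C)C | intermediate
21 | acid chloride of 18 | C=C1[C@@H](O[Si](C)(C)C(C)(C)C)C[C@@H]2[C@](C)(CCC[C@@]2(C)CO[Si](CC)(CC)CC)[C@H]1C[C@@H]1C(C)=CCC(I)=C1C(=O)Cl | intermediate
22 | 1,3-diketone: C1'–CO–CH2–CO–[2-hydroxy-4,6-bis(TBSO)phenyl] | C=C1[C@@H](O[Si](C)(C)C(C)(C)C)C[C@@H]2[C@](C)(CCC[C@@]2(C)CO[Si](CC)(CC)CC)[C@H]1C[C@@H]1C(C)=CCC(I)=C1C(=O)CC(=O)c1c(O)cc(O[Si](C)(C)C(C)(C)C)cc1O[Si](C)(C)C(C)(C)C | intermediate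
23 | iodo chromone: 5,7-bis(TBSO)chromon-2-yl on C1', I on C6' | C=C1[C@@H](O[Si](C)(C)C(C)(C)C)C[C@@H]2[C@](C)(CCC[C@@]2(C)CO[Si](CC)(CC)CC)[C@H]1C[C@@H]1C(C)=CCC(I)=C1c1cc(=O)c2c(O[Si](C)(C)C(C)(C)C)cc(O[Si](C)(C)C(C)(C)C)cc2o1 | intermediate
24 | dimethyl squarate | COC1=C(OC)C(=O)C1=O | starting material
25 | 4-hydroxy-2,3-dimethoxycyclobut-2-en-1-one | COC1=C(OC)C(O)C1=O | intermediate
26 | methyl semisquarate (3-methoxycyclobut-3-ene-1,2-dione) | COC1=CC(=O)C1=O | intermediate
27 | alkenylmagnesium chloride from 23 (MgCl on C6') | C=C1[C@@H](O[Si](C)(C)C(C)(C)C)C[C@@H]2[C@](C)(CCC[C@@]2(C)CO[Si](CC)(CC)CC)[C@H]1C[C@@H]1C(C)=CCC([Mg]Cl)=C1c1cc(=O)c2c(O[Si](C)(C)C(C)(C)C)cc(O[Si](C)(C)C(C)(C)C)cc2o1 | intermediate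
28 | hydroxycyclobutenone: 4-hydroxy-3-methoxy-4-(C6')cyclobut-2-en-1-one, carbinol centre unassigned | C=C1[C@@H](O[Si](C)(C)C(C)(C)C)C[C@@H]2[C@](C)(CCC[C@@]2(C)CO[Si](CC)(CC)CC)[C@H]1C[C@@H]1C(C)=CCC(C2(O)C(OC)=CC2=O)=C1c1cc(=O)c2c(O[Si](C)(C)C(C)(C)C)cc(O[Si](C)(C)C(C)(C)C)cc2o1 | intermediate
29 | dienylketene: C6'–C5'(OH)=C4'(OMe)–C3'H=C2'=O, ring C alkene cis to the ketene | C=C1[C@@H](O[Si](C)(C)C(C)(C)C)C[C@@H]2[C@](C)(CCC[C@@]2(C)CO[Si](CC)(CC)CC)[C@H]1C[C@@H]1C(C)=CCC(/C(O)=C(OC)\C=C=O)=C1c1cc(=O)c2c(O[Si](C)(C)C(C)(C)C)cc(O[Si](C)(C)C(C)(C)C)cc2o1 | intermediate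
30 | dienol: ring D closed, C5'(OH)=C6' enol, C1' quaternary (S) | C=C1[C@@H](O[Si](C)(C)C(C)(C)C)C[C@@H]2[C@](C)(CCC[C@@]2(C)CO[Si](CC)(CC)CC)[C@H]1C[C@@H]1C(C)=CCC2=C(O)C(OC)=CC(=O)[C@@]12c1cc(=O)c2c(O[Si](C)(C)C(C)(C)C)cc(O[Si](C)(C)C(C)(C)C)cc2o1 | intermediate
31 | silyl-protected enedione (7-OTBS, 18-OTES, 5,7-di-OTBS chromone; 12R,1'S,6'R) | C=C1[C@@H](O[Si](C)(C)C(C)(C)C)C[C@@H]2[C@](C)(CCC[C@@]2(C)CO[Si](CC)(CC)CC)[C@H]1C[C@@H]1C(C)=CC[C@H]2C(=O)C(OC)=CC(=O)[C@@]12c1cc(=O)c2c(O[Si](C)(C)C(C)(C)C)cc(O[Si](C)(C)C(C)(C)C)cc2o1 | intermediate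
32 | C18 alcohol (7-OTBS, 5,7-di-OTBS chromone) | C=C1[C@@H](O[Si](C)(C)C(C)(C)C)C[C@@H]2[C@](C)(CCC[C@@]2(C)CO)[C@H]1C[C@@H]1C(C)=CC[C@H]2C(=O)C(OC)=CC(=O)[C@@]12c1cc(=O)c2c(O[Si](C)(C)C(C)(C)C)cc(O[Si](C)(C)C(C)(C)C)cc2o1 | intermediate
33 | C18 aldehyde (tris-silyl dichrostachine H) | C=C1[C@@H](O[Si](C)(C)C(C)(C)C)C[C@@H]2[C@](C)(CCC[C@@]2(C)C=O)[C@H]1C[C@@H]1C(C)=CC[C@H]2C(=O)C(OC)=CC(=O)[C@@]12c1cc(=O)c2c(O[Si](C)(C)C(C)(C)C)cc(O[Si](C)(C)C(C)(C)C)cc2o1 | intermediate
34 | dichrostachine H | C=C1[C@@H](O)C[C@@H]2[C@](C)(CCC[C@@]2(C)C=O)[C@H]1C[C@@H]1C(C)=CC[C@H]2C(=O)C(OC)=CC(=O)[C@@]12c1cc(=O)c2c(O)cc(O)cc2o1 | target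

**Step count.** Total: 23 steps. Longest linear sequence: 19 steps (1–10, 13, 14, 16, 17, 19–23).

**Steps most likely to fail**

Step 20. The dienol 30 may ketonise on the face anti to the chromone and settle as the trans-fused C6' epimer, or ketene 29 may be diverted (closure through the chromone C2=C3 bond, oligomerisation) before it reaches the congested C1'.

Step 19. The Grignard reagents may attack the chromone, the exchange at the tetrasubstituted alkenyl iodide may be slow, or addition may occur in conjugate fashion at the unsubstituted C3' of the semisquarate. The fallback is a Nozaki–Hiyama–Kishi coupling: 23 and 26 with CrCl2 (excess) and NiCl2 (cat.) in DMF/THF at 23 °C. The alkenyl species of trivalent chromium is non-basic, tolerates the chromone and adds to the strained, aldehyde-like ketone carbonyl. It sets out from 23 and comes back at 28 without new intermediates.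

Step 13. Facial selectivity at C12 may be poor, because the catalyst's discrimination of a linear ynal has to override the remote chiral decalin, or the catalyst-bound ynal may react too slowly with the trisubstituted diene. The fallback moves stereocontrol to a covalently bound auxiliary. Propiolic acid is iodinated (N-iodosuccinimide, AgNO3 cat.) to 3-iodopropiolic acid F1. F1 is coupled through its pivaloyl mixed anhydride with lithiated (S)-4-benzyl-2-oxazolidinone to the N-acyl oxazolidinone F2. Et2AlCl-promoted Diels–Alder reaction of 13 with the chelated imide F2 (CH2Cl2, −78 °C) should give cycloadduct F3, with the benzyl group blocking one face. Cleavage with LiOH/H2O2 (THF/H2O, 0 °C) comes back to the route at 18.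

**Further compounds**

F0 | step 19 | none | none
F1 | step 13 | 3-iodopropiolic acid | OC(=O)C#CI
F2 | step 13 | (S)-4-benzyl-3-(3-iodopropioloyl)oxazolidin-2-one | O=C(C#CI)N1C(=O)OC[C@@H]1Cc1ccccc1
F3 | step 13 | N-acyl oxazolidinone cycloadduct (acyl group of 18 on the auxiliary nitrogen) | C=C1[C@@H](O[Si](C)(C)C(C)(C)C)C[C@@H]2[C@](C)(CCC[C@@]2(C)CO[Si](CC)(CC)CC)[C@H]1C[C@@H]1C(C)=CCC(I)=C1C(=O)N1C(=O)OC[C@@H]1Cc1ccccc1
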